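## Retrosynthetic overview
- The last step is a bromonium-induced 6-endo bromoetherification of a tertiary alcohol carrying a prenyl-type alkene. It closes the 3-bromo-2,2-dimethyltetrahydropyran ring and sets the THP C–Br centre.
- The tertiary alcohol comes from the late coupling of a C9 halogenated methyl ketone (the cyclohexane half) with a C6 homoprenyl-cerium reagent (the side-chain half).
- The ketone comes from trans-bromochlorination of (R)-1-(4-methylcyclohex-3-enyl)ethanone. That ketone comes from the enantioselective Diels–Alder aldehyde from isoprene and acrolein.
- The homoprenyl bromide comes from cyclopropyl methyl ketone.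
- Ring order: the cyclohexane forms first (Diels–Alder) and the THP last.

Assumptions:
- The oxazaborolidinium enantiomer is chosen to give the (R)-aldehyde.
- Diastereomers formed in Steps 4, 8 and 9 are separable by chromatography, and only the isomer matching the target is carried forward.

## Route

**Step 1**
Reactants: 1 isoprene; 2 acrolein
Product: 3 (R)-4-methylcyclohex-3-ene-1-carbaldehyde
Conditions: 10 mol% chiral oxazaborolidinium (prolinol-derived B-o-tolyl oxazaborolidine + Tf2NH), CH2Cl2, −78 °C
Reagents that add atoms: none
Why: Lewis-acid-catalysed Diels–Alder of a 2-substituted diene gives the "para" (1,4) regiochemistry. The chiral catalyst shields one face of acrolein and sets C1 as (R).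

**Step 2**
Reactants: 3
Product: 4 1-[(1R)-4-methylcyclohex-3-en-1-yl]ethan-1-ol (epimeric mixture at the carbinol carbon)
Conditions: MeMgBr, THF, −78 → 0 °C; aq NH4Cl
Reagents that add atoms: MeMgBr, C[Mg]Br
Why: Grignard addition to the aldehyde leaves the ring stereocentre untouched. The new carbinol centre is destroyed in the next step, so its configuration is irrelevant.

**Step 3**
Reactants: 4
Product: 5 (R)-1-(4-methylcyclohex-3-en-1-yl)ethan-1-one
Conditions: Dess–Martin periodinane, NaHCO3, CH2Cl2, 0 °C → rt
Reagents that add atoms: none
Why: Buffered, non-basic oxidation of the secondary alcohol avoids epimerising the α-stereocentre and leaves the ring alkene intact.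

**Step 4**
Reactants: 5
Product: 6 1-[(1R,3R,4R)-3-bromo-4-chloro-4-methylcyclohexyl]ethan-1-one
Conditions: NBS, Et4NCl, CH2Cl2, −30 °C (BrCl formed in situ)
Reagents that add atoms:
- NBS, O=C1CCC(=O)N1Br
- Et4NCl, CC[N+](CC)(CC)CC.[Cl-]

Why: Electrophilic bromochlorination proceeds through a bromonium ion opened anti by chloride at the tertiary carbon (Markovnikov), giving trans Br/Cl. The target isomer (Br cis to the acetyl, Cl trans) is the trans-diaxial adduct from the half-chair with the acetyl pseudo-axial. The (1R,3S,4S) epimer from the acetyl-equatorial half-chair forms competitively, so selectivity is modest and the isomers are separated. Halogenating before the coupling avoids competition with the side-chain alkene.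

**Step 5**
Reactants: 7 cyclopropyl methyl ketone
Product: 8 2-cyclopropylpropan-2-ol
Conditions: MeMgBr, Et2O, 0 °C; aq NH4Cl
Reagents that add atoms: MeMgBr, C[Mg]Br
Why: Simple Grignard addition to a ketone; no stereocentre is formed.

**Step 6**
Reactants: 8
Product: 9 5-bromo-2-methylpent-2-ene
Conditions: 48% aq HBr, 0 °C → rt
Reagents that add atoms: HBr, Br
Why: Cyclopropylcarbinyl cation ring-opening by bromide (Julia-type) gives the homoallylic bromide with the trisubstituted alkene.

**Step 7**
Reactants: 9
Product: 10 (4-methylpent-3-en-1-yl)magnesium bromide
Conditions: Mg turnings, cat. I2, THF, 40 °C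
Reagents that add atoms: Mg, [Mg]
Why: Standard Grignard formation; the homoallylic organometallic is stable and does not cyclise.

**Step 8 (late coupling)**
Reactants: 6 (halogenated ketone, C9); 10 (Grignard, C6)
Product: 11 (2R)-2-[(1R,3R,4R)-3-bromo-4-chloro-4-methylcyclohexyl]-6-methylhept-5-en-2-ol
Conditions: anhydrous CeCl3, THF, −78 °C; add 10; then add 6; −78 → −40 °C; aq NH4Cl
Reagents that add atoms: CeCl3, none (Ce is lost on work-up, and the alcohol O comes from the ketone)
Why: The organocerium reagent adds chemoselectively to the ketone. It does not enolise or epimerise C1, and it tolerates the secondary bromide and tertiary chloride. The tertiary carbinol centre is set by Felkin–Anh facial selectivity relative to C1, which is only modest, so the (2R) diastereomer is separated from its epimer.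

**Step 9**
Reactants: 11
Product: 12 Deoxycaespitol, (3S,6R)-3-bromo-6-[(1R,3R,4R)-3-bromo-4-chloro-4-methylcyclohexyl]-2,2,6-trimethyltetrahydro-2H-pyran
Conditions: NBS, CH2Cl2, −20 °C
Reagents that add atoms: NBS, O=C1CCC(=O)N1Br
Why: Bromonium-induced 6-endo cyclisation: the tertiary OH attacks the more substituted alkene carbon anti to Br+. C6 is already fixed, and the chair-like transition state puts the bulky cyclohexyl group equatorial. The new Br is then necessarily equatorial, trans to the cyclohexyl group, which gives the (3S) centre. The only alkene in the molecule is the prenyl alkene, so no chemoselectivity problem arises.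

## Compound list
1 | isoprene | C=CC(C)=C | starting material
2 | acrolein | C=CC=O | starting material
3 | (R)-4-methylcyclohex-3-ene-1-carbaldehyde | O=C[C@@H]1CCC(C)=CC1 | intermediate
4 | 1-[(1R)-4-methylcyclohex-3-en-1-yl]ethan-1-ol (carbinol epimers) | CC(O)[C@@H]1CCC(C)=CC1 | intermediate
5 | (R)-1-(4-methylcyclohex-3-en-1-yl)ethan-1-one | CC(=O)[C@@H]1CCC(C)=CC1 | intermediate
6 | 1-[(1R,3R,4R)-3-bromo-4-chloro-4-methylcyclohexyl]ethan-1-one | CC(=O)[C@@H]1CC[C@@](C)(Cl)[C@H](Br)C1 | intermediate
7 | cyclopropyl methyl ketone | CC(=O)C1CC1 | starting material
8 | 2-cyclopropylpropan-2-ol | CC(C)(O)C1CC1 | intermediate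
9 | 5-bromo-2-methylpent-2-ene | CC(C)=CCCBr | intermediate
10 | (4-methylpent-3-en-1-yl)magnesium bromide | CC(C)=CCC[Mg]Br | intermediate
11 | (2R)-2-[(1R,3R,4R)-3-bromo-4-chloro-4-methylcyclohexyl]-6-methylhept-5-en-2-ol | O[C@@](C)([C@@H]1CC[C@@](C)(Cl)[C@H](Br)C1)CCC=C(C)C | intermediate
12 | Deoxycaespitol | CC1(C)O[C@@](C)([C@@H]2CC[C@@](C)(Cl)[C@H](Br)C2)CC[C@@H]1Br | target

## Totals
- Total steps: 9.
- Longest linear sequence: 6 (Steps 1, 2, 3, 4, 8, 9). The side-chain branch is Steps 5–7.

**Three steps most likely to fail**
1. **Step 4 (ring bromochlorination diastereoselectivity).** The target-configured isomer requires a pseudo-axial acetyl and may be the minor product. Fallback: epoxidise 5 diastereoselectively, open the epoxide with bromide at the secondary carbon to give the trans-bromohydrin, then convert the tertiary OH to Cl with retention via bromonium participation (SOCl2, pyridine).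
2. **Step 8 (Felkin selectivity and C1 epimerisation).** The dr is modest and the α-centre is labile. Fallback: reverse the polarity of the coupling. Convert 3 to the Weinreb amide and add 10 to give the ring ketone, then add MeLi/CeCl3 in place of the Grignard addition to the methyl ketone. If the dr stays poor, resolve the tertiary alcohol by chiral HPLC.
3. **Step 9 (6-endo versus 5-exo, and C3 dr).** NBS can give the 2-(2-bromopropan-2-yl)tetrahydrofuran, or the cis-bromide. Fallback: epoxidise the prenyl alkene of 11 (mCPBA), open the epoxide with CSA (6-endo) to the 3-hydroxy-THP, then convert OH to Br with inversion (PPh3/CBr4, Appel), choosing the epoxide diastereomer that gives the (3S)-bromide.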